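The data are calculated with constants of no real substance.

25.3% of the Z had become L after 0.200 min in the north run, and from that one reading I reckoned how fast the exchange would run in violet.

the same everywhere: Z 20 mM
- south-west: D 0.38 equiv; E 1 equiv; run made earlier
- north: D 2.7 equiv; E 1 equiv; run made earlier
- violet: D 3.00 equiv; E 1.00 equiv; time 5.0 min
- grey: D 1.50 equiv; E 1.00 equiv; time 5.0 min
- ochre: D 0.500 equiv; E 1.00 equiv; time 5.0 min

| run | time / min | L / % | J / % |
|---|---|---|---|
| south-west | 0.200 | 4.1 | 1.8 |
| south-west | 0.417 | 8.8 | 0 |
| south-west | 0.667 | 11.1 | 2.1 |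
| south-west | 1.33 | 14.8 | 0.6 |
| south-west | 2.50 | 18.7 | 1.8 |
| north | 0.200 | 25.3 | 0 |
| north | 0.667 | 52.6 | 5.0 |
| north | 1.33 | 61.2 | 10.0 |
| north | 2.00 | 64.5 | 15.0 |
| north | 2.50 | 64.1 | 14.9 |

(scatter of a reading: 1 percentage point)

- a reading or a percentage of J counts all its forms, free or not

1. which of these holds the largest part of the Z at the end of violet (L / J / Z)
2. which of these holds the largest part of the Z at the end of grey (L / J / Z)
3. which of these holds the largest part of the Z at the end of ochre (L / J / Z)
4. amount of L at the end of violet, in percent of the Z charged

Z takes up D and gives off E to make L, and L can do the same to make J. At the start I took c_D as its charge, so Z falls first-order (pseudo-first-order), with a rate constant proportional to c_D: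

rate constant in north = 1.46 min⁻¹

half-time in north = 0.475 min

half-time in violet = 0.475 min × 2.7 / 3.00 = 0.428 min

I call this h, the exchange half-life: the time in which Z would go half over to L at the charged D, with the way back not counted.

Was the proportion sound? South-west's reading of 8.8% at 0.417 min gave 3.14 min directly, while north scaled to 0.38 equiv of D gave 3.38 min. Within the scatter, it held.

Violet's 5.0 min is 11.7 such half-lives, so I asked where the exchange stands, not how fast it gets there. North's L read 64.5% at 2.00 min and 64.1% at 2.50 min, equal within the scatter of 1 percentage point, which does not show that the north flask had come to rest. Violet charges 3.00 equiv of D against north's 2.7 equiv, so I committed to L near 64.1%. In ochre h is 2.57 min, and its 0.500 equiv of D can exchange at most that share of the Z, so I expected Z to stay ahead.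

The forecast named L for violet, L for grey and Z for ochre, with 61% of L in violet, lower than my figure. Its ground was that “5 min is near equilibrium”.

Violet ended with L at 65.4%, grey with L at 56.9%, and ochre with Z at 71.0%.

    L + D ⇌ E + J (K = 0.660, k = 0.0934 M⁻¹ s⁻¹)
    Z + J ⇌ X, settled at all times (K = 93.0 M⁻¹)
    D → G (k = 0.00406 s⁻¹)
    Z + D ⇌ E + L (K = 15.0, k = 0.480 M⁻¹ s⁻¹)

In violet my h of 0.428 min, or 0.40 min from the constants, lay well below the 2.8 min half-life of D by the loss to G alone, and 61% of the making of L from Z up to the end was done by 0.500 min. L stood at 65.3% at 2.50 min and 65.4% at 5.00 min, while D fell from 33.0% to 17.9% of its charge. In ochre h is 2.57 min, against that same 2.8 min, and at the end D was down to 6.72% of its charge, with L at 27.4%.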